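**Impossible order.** A loss of solid substrate in proportion to its charge is impossible here. That statistical case, first order, takes the same percentage from every charge. Yet by 20.0 h the larch run has lost 24.9% and the ash run 13.4%. In molar terms the losses are 0.120 M and 0.125 M, nearly equal. As read from these two runs, the loss is zero order in the charge.

| flask | solid substrate | remark | time |
|---|---|---|---|
| larch | 0.48 M | run made earlier |  |
| ash | 0.93 M | run made earlier |  |
| delta | 0.50 M |  | 40 h |
| gamma | 1.0 M |  | 40 h |
| alpha | 2.0 M |  | 40 h |

| run | time / h | ring / % | solid substrate / % |
|---|---|---|---|
| larch | 1.50 | 0 | 97.7 |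
| larch | 3.00 | 0.2 | 95.9 |
| larch | 6.00 | 1.0 | 92.0 |
| larch | 10.0 | 3.2 | 86.5 |
| larch | 20.0 | 9.4 | 75.1 |
| ash | 4.00 | 0.8 | 97.2 |
| ash | 8.00 | 1.5 | 95.2 |
| ash | 12.0 | 2.5 | 92.1 |
| ash | 15.0 | 2.9 | 90.5 |
| ash | 20.0 | 5.7 | 86.6 |

(standard deviation of a reading: 0.3 percentage points)

* [ring] (only what is free in solution) at the end for delta, gamma, alpha, in this order
* how the row runs (hardly changes / falls, then rises / rises, then falls / rises all the way / falls all the way)

- at the start none of the solid substrate is in solution
- a reading or a percentage of ring counts all its forms, free or not
- the concentration of ring that is asked is that of its free form alone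
- "hardly changes" means that all values lie within two and a half points (for a concentration: within two and a half percent of the largest)

**Two times.** The feed F, the molar loss of solid substrate per hour over both runs, is 0.00610 M/h. The emptying time is t_x = c/F for a charge c. For delta, with the smallest charge, t_x is 81.9 h, twice the asked 40 h. That emptying time exceeds the asked time, so each flask should keep solid and lose about 0.244 M.

**Own reckoning.** At 20.0 h, ring holds 40.2% of the lost solid substrate in the two runs together. Held at that share, ring ends near 0.0981 M in all three flasks. The forecast, on the ground that “no charge runs out, even at 0.50 M”, gives 0.14 M, 0.14 M and 0.14 M, hardly changes, a level above this reckoning.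

**The result.** Free ring ends at 0.106 M, 0.106 M and 0.107 M: hardly changes. Delta has lost 0.236 M of solid substrate and alpha 0.236 M, against F·t of 0.244 M.

    starting material → ring (k = 0.0700 /h)
    solid substrate ⇌ starting material, rate k2*(cs2 - [starting material]) while solid is left; crystals form when [starting material] > cs2 (solubility = 0.510 M, k = 0.0130 /h)
    ring → over-reaction product (k = 0.0260 /h)
    2 starting material → open dimer (k = 0.0130 /M/h)
    crystals ⇌ ring, rate k5*(cs5 - [ring]) while solid is left; crystals form when [ring] > cs5 (solubility = 0.870 M, k = 1.80 /h)

At 19.3 h, dissolved ring in delta is made 3.78 times faster than it is used up. Its half-life in delta by conversion into over-reaction product alone is 27 h, shorter than the asked time, and at 40.0 h delta holds over-reaction product amounting to 10.1% of its charge.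

The readings are calculated with made-up constants, and the scatter is random.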